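**Retrosynthetic overview**
- The target is reached by one final hydrogenolysis of a depside in which the two ring A phenols are benzyl ethers and the ring B acid is a 2,4,6-trimethylbenzyl ester.
- Key disconnection: the depside ester is cut at the aryl C–O bond of ring B, not at the acyl C–O bond. The ring A carboxylate acts as O-nucleophile toward a ring B arylboronic acid in a copper-mediated oxidative coupling, so the hindered keto acid is never activated as an acyl donor (activation would invite closure to a 3-pentylisocoumarin).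
- The ring B boron is placed by sterically controlled iridium C–H borylation para to the ester, so ring B never carries a free phenol and starts from plain 2-methoxy-6-methylbenzoic acid.
- Both 2-oxoheptyl chains come from lateral lithiation of the ortho-toluates and acylation with one Weinreb amide of hexanoic acid.
- No ring is formed in the route: both benzene rings are bought (methyl orsellinate for ring A, 2-methoxy-6-methylbenzoic acid for ring B).

Assumption: the target SMILES has no stereocentre and no stereogenic double bond, so the compound is achiral and the route needs no stereocontrol.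

**Route**

Step 1
Reactants: 1 hexanoyl chloride; 2 N,O-dimethylhydroxylamine hydrochloride
Product: 4 N-methoxy-N-methylhexanamide, via free N,O-dimethylhydroxylamine 3 (not isolated)
Conditions: K2CO3 (2.2 equiv), EtOAc/H2O (1:1), 0 °C to rt
Reagents that add atoms: N,O-dimethylhydroxylamine hydrochloride 2, Cl.CNOC
Why: Schotten–Baumann amide formation, in which carbonate frees amine 3 from its salt and the amine acylates far faster than water hydrolyses the acid chloride.

Step 2
Reactants: 5 methyl orsellinate (methyl 2,4-dihydroxy-6-methylbenzoate); 6 benzyl bromide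
Product: 8 methyl 2,4-bis(benzyloxy)-6-methylbenzoate, via 4-O-benzyl monoether 7 (not isolated)
Conditions: BnBr (2.5 equiv), K2CO3 (3 equiv), DMF, 60 °C
Reagents that add atoms: benzyl bromide 6, BrCc1ccccc1
Why: Williamson ether synthesis, in which the free 4-OH is benzylated first and the hydrogen-bonded 2-OH follows with excess halide and heat, while the hindered methyl ester is untouched.

Step 3
Reactants: 8 methyl 2,4-bis(benzyloxy)-6-methylbenzoate; 4 N-methoxy-N-methylhexanamide
Product: 11 methyl 2,4-bis(benzyloxy)-6-(2-oxoheptyl)benzoate, via benzylic lithium species 9 (not isolated), via lithium tetrahedral adduct 10 (not isolated)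
Conditions: LiN(iPr)2 (1.15 equiv), THF, −78 °C; then 4 (1.3 equiv), −78 to −40 °C; 1 M HCl quench
Reagents that add atoms: N-methoxy-N-methylhexanamide 4, CCCCCC(=O)N(C)OC
Why: Lateral (benzylic) lithiation of an ortho-toluate followed by Weinreb ketone synthesis, where the ester-stabilised benzylic anion adds once to the amide and the chelated adduct holds until the acid quench, so neither over-addition nor enolate chemistry of the product ketone occurs.

Step 4
Reactants: 11 methyl 2,4-bis(benzyloxy)-6-(2-oxoheptyl)benzoate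
Product: 13 2,4-bis(benzyloxy)-6-(2-oxoheptyl)benzoic acid, via potassium carboxylate 12 (not isolated)
Conditions: KOH (6 equiv), EtOH/H2O (3:1), 80 °C; then 1 M HCl, 0 °C, to pH 3
Reagents that add atoms: potassium hydroxide, [K+].[OH-]
Why: Saponification (alkaline ester hydrolysis), helped at this hindered ester by the neighbouring side-chain carbonyl, with aryl benzyl ethers and the ketone stable to aqueous base and cold acidification giving the free acid.

Step 5
Reactants: 14 2-methoxy-6-methylbenzoic acid; 15 2,4,6-trimethylbenzyl chloride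
Product: 16 2,4,6-trimethylbenzyl 2-methoxy-6-methylbenzoate
Conditions: Cs2CO3 (1.2 equiv), DMF, rt
Reagents that add atoms: 2,4,6-trimethylbenzyl chloride 15, Cc1cc(C)c(CCl)c(C)c1
Why: Carboxylate O-alkylation (SN2 at the benzylic chloride) bypasses the hindered carbonyl carbon, and this ester is chosen because its two ring C–H bonds are flanked by methyl groups and so stay out of the later C–H borylation, yet it still leaves by hydrogenolysis.

Step 6
Reactants: 16 2,4,6-trimethylbenzyl 2-methoxy-6-methylbenzoate; 4 N-methoxy-N-methylhexanamide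
Product: 19 2,4,6-trimethylbenzyl 2-methoxy-6-(2-oxoheptyl)benzoate, via benzylic lithium species 17 (not isolated), via lithium tetrahedral adduct 18 (not isolated)
Conditions: LiN(iPr)2 (1.15 equiv), THF, −78 °C; then 4 (1.3 equiv), −78 to −40 °C; 1 M HCl quench
Reagents that add atoms: N-methoxy-N-methylhexanamide 4, CCCCCC(=O)N(C)OC
Why: Lateral lithiation and Weinreb ketone synthesis as in step 3, with the bulky doubly ortho-substituted ester suppressing self-condensation of the benzylic anion.

Step 7
Reactants: 19 2,4,6-trimethylbenzyl 2-methoxy-6-(2-oxoheptyl)benzoate; 20 bis(pinacolato)diboron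
Product: 22 [3-methoxy-5-(2-oxoheptyl)-4-{[(2,4,6-trimethylbenzyl)oxy]carbonyl}phenyl]boronic acid, via pinacol boronate 21 (not isolated)
Conditions: [Ir(cod)(OMe)]2 (1.5 mol %), 4,4′-di-tert-butyl-2,2′-bipyridine (3 mol %), B2pin2 (1.0 equiv), THF, 65 °C; then NaIO4 (3 equiv), NH4OAc (3 equiv), acetone/H2O (1:1), rt
Reagents that add atoms: bis(pinacolato)diboron 20, CC1(C)OB(OC1(C)C)B1OC(C)(C)C(C)(C)O1; water, O
Why: Iridium-catalysed aromatic C–H borylation (Hartwig–Miyaura–Ishiyama type) is sterically controlled, so boron enters at the only ring C–H without an ortho substituent (C4, para to the ester) and the flanked C–H bonds of the ester group are left alone, after which periodate cleaves the pinacol ester to the boronic acid.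

Step 8
Reactants: 13 2,4-bis(benzyloxy)-6-(2-oxoheptyl)benzoic acid; 22 the ring B boronic acid
Product: 23 3-methoxy-5-(2-oxoheptyl)-4-{[(2,4,6-trimethylbenzyl)oxy]carbonyl}phenyl 2,4-bis(benzyloxy)-6-(2-oxoheptyl)benzoate
Conditions: 22 (1.5 equiv), Cu(OTf)2 (0.5 equiv), urea (1.0 equiv), 2,6-lutidine (1.2 equiv), EtOAc, dry air, 50 °C
Reagents that add atoms: none
Why: Chan–Lam-type oxidative C–O coupling, in which the divalent copper carboxylate of 13 transmetalates with the arylboronic acid, oxidation to trivalent copper and C–O reductive elimination give the aryl ester, the hindered acid reacting only through its oxygen so that its ortho substituents do not block the bond formation and no activated acyl species can close onto the ketone (triflate, unlike acetate, cannot compete as O-nucleophile).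

Step 9
Reactants: 23 the protected depside
Product: 24 arthonioic acid, 4-{[2,4-dihydroxy-6-(2-oxoheptyl)benzoyl]oxy}-2-methoxy-6-(2-oxoheptyl)benzoic acid
Conditions: H2 (1 atm), 20% Pd(OH)2/C, EtOAc, rt
Reagents that add atoms: none
Why: Catalytic hydrogenolysis of benzylic C–O bonds removes both benzyl ethers and the 2,4,6-trimethylbenzyl ester, in no fixed order, under neutral conditions that leave the aryl ester, the two dialkyl ketones and the methyl ether intact.

**Compound list**

1 | hexanoyl chloride | CCCCCC(=O)Cl | starting material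
2 | N,O-dimethylhydroxylamine hydrochloride | Cl.CNOC | starting material
3 | N,O-dimethylhydroxylamine (free base) | CNOC | intermediate
4 | N-methoxy-N-methylhexanamide | CCCCCC(=O)N(C)OC | intermediate
5 | methyl orsellinate (methyl 2,4-dihydroxy-6-methylbenzoate) | COC(=O)c1c(C)cc(O)cc1O | starting material
6 | benzyl bromide | BrCc1ccccc1 | starting material
7 | methyl 4-(benzyloxy)-2-hydroxy-6-methylbenzoate | COC(=O)c1c(C)cc(OCc2ccccc2)cc1O | intermediate
8 | methyl 2,4-bis(benzyloxy)-6-methylbenzoate | COC(=O)c1c(C)cc(OCc2ccccc2)cc1OCc1ccccc1 | intermediate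
9 | [3,5-bis(benzyloxy)-2-(methoxycarbonyl)benzyl]lithium | [Li]Cc1cc(OCc2ccccc2)cc(OCc2ccccc2)c1C(=O)OC | intermediate
10 | lithium alkoxide of methyl 2,4-bis(benzyloxy)-6-{2-hydroxy-2-[methoxy(methyl)amino]heptyl}benzoate | CCCCCC(O[Li])(Cc1cc(OCc2ccccc2)cc(OCc2ccccc2)c1C(=O)OC)N(C)OC | intermediate
11 | methyl 2,4-bis(benzyloxy)-6-(2-oxoheptyl)benzoate | CCCCCC(=O)Cc1cc(OCc2ccccc2)cc(OCc2ccccc2)c1C(=O)OC | intermediate
12 | potassium 2,4-bis(benzyloxy)-6-(2-oxoheptyl)benzoate | CCCCCC(=O)Cc1cc(OCc2ccccc2)cc(OCc2ccccc2)c1C(=O)[O-].[K+] | intermediate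
13 | 2,4-bis(benzyloxy)-6-(2-oxoheptyl)benzoic acid | CCCCCC(=O)Cc1cc(OCc2ccccc2)cc(OCc2ccccc2)c1C(=O)O | intermediate
14 | 2-methoxy-6-methylbenzoic acid | COc1cccc(C)c1C(=O)O | starting material
15 | 2,4,6-trimethylbenzyl chloride | Cc1cc(C)c(CCl)c(C)c1 | starting material
16 | 2,4,6-trimethylbenzyl 2-methoxy-6-methylbenzoate | COc1cccc(C)c1C(=O)OCc1c(C)cc(C)cc1C | intermediate
17 | [3-methoxy-2-{[(2,4,6-trimethylbenzyl)oxy]carbonyl}benzyl]lithium | [Li]Cc1cccc(OC)c1C(=O)OCc1c(C)cc(C)cc1C | intermediate
18 | lithium alkoxide of 2,4,6-trimethylbenzyl 2-{2-hydroxy-2-[methoxy(methyl)amino]heptyl}-6-methoxybenzoate | CCCCCC(O[Li])(Cc1cccc(OC)c1C(=O)OCc1c(C)cc(C)cc1C)N(C)OC | intermediate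
19 | 2,4,6-trimethylbenzyl 2-methoxy-6-(2-oxoheptyl)benzoate | CCCCCC(=O)Cc1cccc(OC)c1C(=O)OCc1c(C)cc(C)cc1C | intermediate
20 | bis(pinacolato)diboron | CC1(C)OB(OC1(C)C)B1OC(C)(C)C(C)(C)O1 | starting material
21 | 2,4,6-trimethylbenzyl 2-methoxy-6-(2-oxoheptyl)-4-(4,4,5,5-tetramethyl-1,3,2-dioxaborolan-2-yl)benzoate | CCCCCC(=O)Cc1cc(B2OC(C)(C)C(C)(C)O2)cc(OC)c1C(=O)OCc1c(C)cc(C)cc1C | intermediate
22 | [3-methoxy-5-(2-oxoheptyl)-4-{[(2,4,6-trimethylbenzyl)oxy]carbonyl}phenyl]boronic acid | CCCCCC(=O)Cc1cc(B(O)O)cc(OC)c1C(=O)OCc1c(C)cc(C)cc1C | intermediate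
23 | 3-methoxy-5-(2-oxoheptyl)-4-{[(2,4,6-trimethylbenzyl)oxy]carbonyl}phenyl 2,4-bis(benzyloxy)-6-(2-oxoheptyl)benzoate | CCCCCC(=O)Cc1cc(OCc2ccccc2)cc(OCc2ccccc2)c1C(=O)Oc1cc(CC(=O)CCCCC)c(C(=O)OCc2c(C)cc(C)cc2C)c(OC)c1 | intermediate
24 | arthonioic acid | CCCCCC(=O)Cc1cc(O)cc(O)c1C(=O)Oc1cc(CC(=O)CCCCC)c(C(=O)O)c(OC)c1 | target

**Step count and risks**

Total steps: 9. Longest linear sequence: 5 steps (for example steps 5, 6, 7, 8, 9 from 14; steps 2, 3, 4, 8, 9 from 5 are equally long).

Most likely to fail, step 8 (copper-mediated aryl ester formation). The risks are protodeboronation or phenol formation from 22 and Lewis-acid induced closure of keto acid 13. The fallback keeps the carboxylate as nucleophile but changes the ring B partner and the metal. It sets out from pinacol boronate 21 (step 7 stopped before the periodate stage) and comes back to the route at 23. CuBr2 (3 equiv) in MeOH/H2O at 80 °C converts 21 by ipso-bromodeboronation into 2,4,6-trimethylbenzyl 4-bromo-2-methoxy-6-(2-oxoheptyl)benzoate F1. F1 and acid 13 are then joined by nickel catalysis under blue light (NiBr2·glyme 5 mol %, 4,4′-di-tert-butyl-2,2′-bipyridine, Ir(ppy)3 1 mol % as triplet sensitiser, N-tert-butylisopropylamine, DMF, rt). Oxidative addition of the electron-poor aryl bromide to low-valent nickel and light-driven C–O reductive elimination from the aryl nickel carboxylate give 23.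

Second, step 7 (C–H borylation next to an enolisable benzylic ketone). The risks are ketone reduction by the boron hydride formed and loss of material in the periodate stage. The fallback masks the ketone before the borylation. It sets out from 19 and comes back to the route at 21. 1,2-Bis(trimethylsilyloxy)ethane with catalytic TMSOTf in CH2Cl2 at −78 to −20 °C gives 2,4,6-trimethylbenzyl 2-methoxy-6-[(2-pentyl-1,3-dioxolan-2-yl)methyl]benzoate F2. The same iridium borylation then gives 2,4,6-trimethylbenzyl 2-methoxy-6-[(2-pentyl-1,3-dioxolan-2-yl)methyl]-4-(4,4,5,5-tetramethyl-1,3,2-dioxaborolan-2-yl)benzoate F3. 1 M HCl in THF at rt removes the dioxolane to give 21, which goes on through the periodate stage of step 7.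

Third, step 4 (saponification of the hindered keto ester). The risk is base-induced Dieckmann-type C-acylation of the ketone enolate onto the ester instead of hydrolysis. The fallback hydrolyses the ester before the ketone exists and installs the side chain on the acid dianion. It sets out from 8 and comes back to the route at 13. KOH in DMSO/H2O at 100 °C gives potassium 2,4-bis(benzyloxy)-6-methylbenzoate F4, and acidification gives 2,4-bis(benzyloxy)-6-methylbenzoic acid F5. LiN(iPr)2 (2.3 equiv) in THF at −78 to 0 °C forms the dilithio carboxylate benzyl dianion F6, which adds to amide 4 at −78 °C to give the dilithium tetrahedral adduct F7. Quenching with 1 M HCl releases keto acid 13.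

Further compounds
F1 | step 8 | 2,4,6-trimethylbenzyl 4-bromo-2-methoxy-6-(2-oxoheptyl)benzoate | CCCCCC(=O)Cc1cc(Br)cc(OC)c1C(=O)OCc1c(C)cc(C)cc1C
F2 | step 7 | 2,4,6-trimethylbenzyl 2-methoxy-6-[(2-pentyl-1,3-dioxolan-2-yl)methyl]benzoate | CCCCCC1(Cc2cccc(OC)c2C(=O)OCc2c(C)cc(C)cc2C)OCCO1
F3 | step 7 | 2,4,6-trimethylbenzyl 2-methoxy-6-[(2-pentyl-1,3-dioxolan-2-yl)methyl]-4-(4,4,5,5-tetramethyl-1,3,2-dioxaborolan-2-yl)benzoate | CCCCCC1(Cc2cc(B3OC(C)(C)C(C)(C)O3)cc(OC)c2C(=O)OCc2c(C)cc(C)cc2C)OCCO1
F4 | step 4 | potassium 2,4-bis(benzyloxy)-6-methylbenzoate | Cc1cc(OCc2ccccc2)cc(OCc2ccccc2)c1C(=O)[O-].[K+]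
F5 | step 4 | 2,4-bis(benzyloxy)-6-methylbenzoic acid | Cc1cc(OCc2ccccc2)cc(OCc2ccccc2)c1C(=O)O
F6 | step 4 | lithium 2,4-bis(benzyloxy)-6-(lithiomethyl)benzoate | [Li]Cc1cc(OCc2ccccc2)cc(OCc2ccccc2)c1C(=O)O[Li]
F7 | step 4 | dilithium salt of 2,4-bis(benzyloxy)-6-{2-hydroxy-2-[methoxy(methyl)amino]heptyl}benzoic acid | CCCCCC(O[Li])(Cc1cc(OCc2ccccc2)cc(OCc2ccccc2)c1C(=O)O[Li])N(C)OC
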